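# Proposed total synthesis of guajadial D (19)

## Analysis of the target

Guajadial D (19) is a spiro compound. C4 of a cadinane-type decalin (ring A: C1, C6–C10; ring B: C1–C6, with C5=C6) is also C2′ of a 5′,7′-dihydroxy-6′,8′-diformyl-4′-phenylchroman (pyran ring: O1′, C2′ = C4, C3′ = C15, C4′, C4a′, C8a′). There are five stereocentres. C7 (S, isopropyl) and C10 (R, methyl) are trans on ring A, which is the pattern of (–)-menthone. C1 (R) has H-1 cis to H-10, so C2 is cis to the methyl group and axial on ring A; this is the less stable ring fusion. C4 (S) carries O1′ trans to H-1 across ring B, and C4′ (S) carries phenyl cis to C3.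

The feature that drives the plan is in ring B: H-1 and O1′ sit on opposite faces at the two ends of the C4–C5=C6 allyl unit. Ring B is therefore the formal trans-1,4-adduct of H and an aryloxy group to a diene C1=C6–C5=C4.

The sensitive groups are the tertiary allylic aryl ether at C4 (ionisable under acid, with a vinylogous-acid aryloxide as leaving group once the ring is formylated), two aldehydes, two free phenols, and the C5=C6 bond, which can migrate through the allyl cation and erase C1 or C7. The hard points are three: the oxygenated quaternary spiro centre; C1, which is the vinylogous α-position of any C4 carbonyl and would equilibrate to the wrong epimer in enone-based routes; and C4′, which the spiro atom isolates from the terpene stereocentres.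

## Retrosynthetic reasoning

**Formyl groups last (19 ⇒ 17).** The two C–CHO bonds at C6′ and C8′ are cut first. The aldehydes would not survive the organometallic steps, and the phloroglucinol-type ring of 17 is formylated at exactly these two positions by a Vilsmeier–Haack reaction. No protecting group then has to be removed from the finished, acid-labile ether.

**Key disconnection (17 ⇒ 16).** The O1′–C4 bond and the C1–H bond are cut together. The precursor 16 holds a ring-B 1,3-diene (C1=C6–C5=C4) and a free phenol tethered through C15 and C4′. Forward, a Brønsted acid must protonate C1 and the phenol must capture the resulting C4–C5–C6 allyl cation at C4. One operation then closes the pyran ring, creates the spiro centre, places the double bond at C5=C6 and sets C1 and C4. The cut is made here because C1 is the one centre that alkylation and annulation chemistry set the wrong way: carbon electrophiles enter trans to the C10 methyl group, whereas the target needs the hydrogen delivered last, anti to that methyl. It also means that C1 never has to be carried as a labile centre next to a carbonyl.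

**Ring B (16 ⇒ 15 ⇒ 14 ⇒ 13).** After removal of the silyl groups (16 ⇒ 15), the C4=C5 bond is cut by ring-closing metathesis to give triene 14. Its vinyl group on C6 (the future C5) comes from the enol triflate 13 by coupling with a vinylstannane. An enol triflate is chosen because it fixes the C1=C6 bond without any cation chemistry that could move the double bond towards C7.

**Union of the halves (13 ⇒ 4 + 10).** The C2–C3 bond is cut. Forward, the allylsilane 10 adds in a Hosomi–Sakurai reaction to the methylidene ketone 4. This gives the C1=C6 enolate regiospecifically, and it is trapped as the triflate. Two of the stereocentres (C7, C10) come in with 4 and one (C4′) with 10, so the halves are joined after their stereochemistry is secure.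

**Aryl half (10 ⇒ 9 ⇒ 7 ⇒ 6 ⇒ 5).** The lactone carbonyl carbon of 7 is the future spiro carbon C4. Double addition of a silylmethyl Grignard reagent and Peterson elimination turn it into the 2-substituted allylsilane 9, silylated to 10. The benzylic centre is cut back to the achiral coumarin 6 (from 5); forward it is set by a chiral copper hydride catalyst, so it does not depend on the terpene.

**Terpene half (4 ⇒ 1).** The methylidene carbon (future C2) is cut from 4, leaving 1, which supplies ring A with C7 and C10 in the correct absolute configuration.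

## Alternatives that were turned down

**Alternative 1: three-component o-quinone methide hetero-Diels–Alder (the textbook, biomimetic route).**
- Disconnection: O1′–C4 and C15–C4′.
- Forward key step: Knoevenagel condensation of 2,4-diformylphloroglucinol A3 with benzaldehyde gives o-quinone methide A4, which adds across the exocyclic C4=C15 bond of diene A2.
- Turned down because:
  - A2 is only reached from 1 through nor-enone A1 (Robinson annulation, then Wittig methylenation). In A1, C1 is enolisable through the dienol and should settle in the all-equatorial form, which is the C1 epimer of what A2 needs.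
  - The cycloaddition creates C4′ with no control element (endo and exo approach of the phenyl group), and the face of attack at C4 depends on a diene that also isomerises and dimerises under the acidic, hot conditions.
  - It is the route that would be drawn first and leaves the two hardest centres to chance.

**Alternative 2: cationic [3+3] annulation of the free phloroglucinol.**
- Disconnection: C4a′–C4′ and O1′–C4.
- Forward key step: addition of a styryl Grignard reagent to the C1 epimer of A1 gives bis-allylic carbinol A5. Acid ionises it to a pentadienyl cation, which A3 attacks at the benzylic end (Friedel–Crafts) before the phenol closes onto C4.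
- Turned down because:
  - The route is very short, but C4′ is formed intermolecularly at the cation terminus farthest from every stereocentre.
  - The nucleophile A3 is deactivated by two formyl groups, so the cation has time to lose H-7.
  - C1 again has to be carried in the unstable configuration of the enone.

**Alternative 3: Diels–Alder construction of ring B on a chroman.**
- Disconnection: C1–C2 and C3–C4.
- Forward key step: the 2-alkylidenechroman diene A6 (C1=C6–C5=C4, with C4 the enol ether carbon) reacts with an ethene surrogate such as phenyl vinyl sulfone.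
- Turned down because:
  - The dienophile should add to C1 anti to the C10 methyl group, which puts C2 trans to the methyl group, the wrong C1 configuration.
  - Ethene itself is unreactive, so a surrogate and its removal add at least two steps.
  - The enol ether geometry and the face of C4 are additional open questions.

Key step: step 10

Numbering and assumptions:
- Terpenoid atoms carry cadinane locants (C1–C15) and chroman atoms primed locants, as defined in the analysis.
- The ligand enantiomer in step 3 is taken as the one that gives (S)-7; if the sense of induction is the opposite, the other enantiomer is used.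
- Compound 5 is taken as commercially available.

## Route

Step 1
Reactants: 1 (–)-menthone [(2S,5R)-5-methyl-2-(propan-2-yl)cyclohexan-1-one]
Product: 4 (3R,6S)-3-methyl-2-methylidene-6-(propan-2-yl)cyclohexan-1-one, via Mannich base 2 (not isolated), via methiodide 3 (not isolated)
Conditions: LiN(iPr)2, THF, –78 °C; H2C=NMe2+ I–, –78 → 0 °C; MeI, Et2O, 20 °C; aq NaHCO3/CH2Cl2, 20 °C; used at once
Reagents that add atoms: dimethyl(methylidene)ammonium iodide, C=[N+](C)C.[I-]
Why: Kinetic deprotonation takes the CH2 α-carbon only, the Mannich reaction with the preformed iminium salt and the mild elimination of the quaternary ammonium salt give the α-methylidene ketone; no equilibrating base touches C7 (isopropyl), and no stereocentre is created.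

Step 2
Reactants: 5 5,7-dihydroxy-4-phenyl-2H-chromen-2-one
Product: 6 5,7-bis(tert-butyldimethylsilyloxy)-4-phenyl-2H-chromen-2-one
Conditions: TBSCl, imidazole, DMF, 20 °C
Reagents that add atoms: tert-butyl(chloro)dimethylsilane, CC(C)(C)[Si](C)(C)Cl
Why: Silyl ether formation on both phenols keeps acidic OH groups away from the copper hydride and from the Grignard reagent and is removable at the end with fluoride; no stereocentre.

Step 3
Reactants: 6
Product: 7 (4S)-5,7-bis(tert-butyldimethylsilyloxy)-4-phenylchroman-2-one
Conditions: Cu(OAc)2·H2O (3 mol%), (S)-DTBM-SEGPHOS (3 mol%), (EtO)2MeSiH, t-BuOH, toluene, 0 → 20 °C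
Reagents that add atoms: none
Why: Copper-hydride-catalysed asymmetric conjugate reduction of a β,β-disubstituted unsaturated lactone, a reaction type known for 4-arylcoumarins; ligand-controlled hydride delivery to C4′ sets the benzylic centre, and t-BuOH protonates the silyl ketene acetal before the lactone is reduced further.

Step 4
Reactants: 7
Product: 9 3,5-bis(tert-butyldimethylsilyloxy)-2-[(1S)-1-phenyl-3-[(trimethylsilyl)methyl]but-3-en-1-yl]phenol, via carbinol 8 (not isolated)
Conditions: Me3SiCH2MgCl (4 equiv), CeCl3, THF, –78 → 20 °C; aq NH4Cl; crude, SiO2, CH2Cl2, 20 °C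
Reagents that add atoms: (trimethylsilyl)methylmagnesium chloride, C[Si](C)(C)C[Mg]Cl
Why: Double addition of the silylmethyl organocerium reagent to the lactone and Peterson elimination of the bis(β-silyl) carbinol give the 2-substituted allylsilane; the lactone carbon becomes C4, and C4′ is β to the carbonyl group and cannot epimerise.

Step 5
Reactants: 9
Product: 10 trimethyl{(4S)-2-methylidene-4-phenyl-4-[2,4,6-tris(tert-butyldimethylsilyloxy)phenyl]butyl}silane
Conditions: TBSCl, imidazole, DMF, 40 °C
Reagents that add atoms: tert-butyl(chloro)dimethylsilane, CC(C)(C)[Si](C)(C)Cl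
Why: Silyl ether formation masks the phenol that would otherwise be sulfonylated in step 6 or add to the alkene under acid; the aryl ring becomes symmetric, so that either ortho oxygen can later close the pyran ring.

Step 6
Reactants: 4, 10
Product: 13 (3R,6S)-3-methyl-2-{(5S)-3-methylidene-5-phenyl-5-[2,4,6-tris(tert-butyldimethylsilyloxy)phenyl]pentyl}-6-(propan-2-yl)cyclohex-1-en-1-yl trifluoromethanesulfonate, via trimethylsilyl enol ether 11 (not isolated), via lithium enolate 12 (not isolated)
Conditions: HNTf2 (5 mol%), CH2Cl2, –78 °C; Et3N (10 mol%), concentrate; MeLi, THF, 0 °C; N-(5-chloropyridin-2-yl)triflimide, –78 → 20 °C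
Reagents that add atoms: N-(5-chloropyridin-2-yl)-1,1,1-trifluoro-N-(trifluoromethylsulfonyl)methanesulfonamide, FC(F)(F)S(=O)(=O)N(c1ccc(Cl)cn1)S(=O)(=O)C(F)(F)F
Why: Hosomi–Sakurai conjugate allylation catalysed by Me3SiNTf2 formed in situ: the γ-carbon of 10 adds to the unsubstituted methylidene carbon of 4 (C2–C3 bond) and silicon passes to the enolate oxygen, so the C1=C6 enol ether forms regiospecifically; Si–O cleavage with MeLi and O-sulfonylation of the lithium enolate are standard, and C1 is deliberately left sp2.

Step 7
Reactants: 13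
Product: 14 tert-butyl-[2-[(1S)-5-[(3S,6R)-2-ethenyl-6-methyl-3-(propan-2-yl)cyclohex-1-en-1-yl]-3-methylidene-1-phenylpentyl]-3,5-bis(tert-butyldimethylsilyloxy)phenoxy]dimethylsilane
Conditions: Bu3SnCH=CH2, Pd(PPh3)4 (5 mol%), LiCl, THF, 65 °C
Reagents that add atoms: tributyl(ethenyl)stannane, C=C[Sn](CCCC)(CCCC)CCCC
Why: Stille coupling of an alkenyl triflate (chloride-assisted) brings in C5 as a vinyl group; aryl silyl ethers and the 1,1-disubstituted alkene are inert.

Step 8
Reactants: 14
Product: 15 tert-butyl-[2-[(1S)-2-[(5S,8R)-8-methyl-5-(propan-2-yl)-1,2,5,6,7,8-hexahydronaphthalen-3-yl]-1-phenylethyl]-3,5-bis(tert-butyldimethylsilyloxy)phenoxy]dimethylsilane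
Conditions: second-generation Hoveyda–Grubbs catalyst RuCl2(H2IMes)(=CH-C6H4-2-OiPr) (5 mol%), degassed toluene, 60 °C
Reagents that add atoms: none
Why: Ring-closing metathesis between the terminal vinyl group and the 1,1-disubstituted alkene closes ring B through a trisubstituted C4=C5 bond; the tetrasubstituted C1=C6 bond cannot take part, and loss of ethene drives the six-membered ring closure.

Step 9
Reactants: 15
Product: 16 2-[(1S)-2-[(5S,8R)-8-methyl-5-(propan-2-yl)-1,2,5,6,7,8-hexahydronaphthalen-3-yl]-1-phenylethyl]benzene-1,3,5-triol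
Conditions: Bu4NF, AcOH, degassed THF, 0 °C; pH 7 work-up, no silica gel
Reagents that add atoms: none
Why: Fluoride cleavage of the three aryl silyl ethers under buffered, non-acidic conditions leaves the acid-labile diene and the C7 and C10 centres untouched.

Step 10
Reactants: 16
Product: 17 (1R,4S,7S,10R,4′S)-4′-phenylspiro[cadin-5-ene-4,2′-chroman]-5′,7′-diol
Conditions: (±)-camphor-10-sulfonic acid (10 mol%), degassed CH2Cl2 (0.01 M), –40 → –10 °C; Et3N quench
Reagents that add atoms: none
Why: Protonation of the ring-B diene at C1 gives the C4–C5–C6 allyl cation, tertiary at both ends, which an ortho-phenol captures at C4; this is the Brønsted-acid-catalysed hydroalkoxylation of a 1,3-diene by a phenol, the reaction type behind chroman syntheses from phenols and dienes. The pyran ring closes in a 6-exo sense: oxygen attacks the allyl terminus C4 and the C5=C6 bond stays outside the new ring, whereas attack at C6 would need an eight-membered ring. Protonation should go to C1 and not to C4, because the C5–C6–C1 cation has a secondary terminus, cannot be trapped in a six-membered ring and can only revert. C1 is controlled by ring A: A(1,2) strain between the C10 methyl group and C2, and between the C7 isopropyl group and C5, holds both substituents pseudoaxial on opposite faces of the diene, and the proton should add axially to C1 anti to the pseudoaxial methyl group, which places H-1 cis to H-10. C4 is controlled by ring B: the cation should sit in the envelope that keeps C10 pseudoequatorial and H-1 pseudoaxial, and axial attack leading directly to the half-chair puts O1′ trans to H-1. C4′ is already fixed, so both new centres depend on ring A alone. The step needs capture to outrun loss of H-7 from the cation and intermolecular C-alkylation; the intramolecular six-membered capture, high dilution and low temperature should secure this.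

Step 11
Reactants: 17
Product: 19 guajadial D [(1R,4S,7S,10R,4′S)-5′,7′-dihydroxy-4′-phenylspiro[cadin-5-ene-4,2′-chroman]-6′,8′-dicarbaldehyde], via bis-iminium chloride 18 (not isolated)
Conditions: POCl3, DMF, EtOAc, 0 → 20 °C; aq NaOAc, 20 °C
Reagents that add atoms: N,N-dimethylformamide, CN(C)C=O; water, O
Why: Vilsmeier–Haack formylation attacks the phloroglucinol-type ring at its two free positions C6′ and C8′, the standard entry to 2,4-diformylphloroglucinols, and buffered hydrolysis of the bis-iminium salt releases the aldehydes; no stereocentre is touched as long as the allylic ether does not ionise.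

## Compound list

1 | (–)-menthone, (2S,5R)-5-methyl-2-(propan-2-yl)cyclohexan-1-one | CC(C)[C@@H]1CC[C@@H](C)CC1=O | starting material
2 | (3R,6S)-2-[(dimethylamino)methyl]-3-methyl-6-(propan-2-yl)cyclohexan-1-one (both C2 epimers) | CC(C)[C@@H]1CC[C@@H](C)C(CN(C)C)C1=O | intermediate
3 | trimethyl{[(3R,6S)-3-methyl-2-oxo-6-(propan-2-yl)cyclohexyl]methyl}ammonium iodide (both C2 epimers) | CC(C)[C@@H]1CC[C@@H](C)C(C[N+](C)(C)C)C1=O.[I-] | intermediate
4 | (3R,6S)-3-methyl-2-methylidene-6-(propan-2-yl)cyclohexan-1-one | CC(C)[C@@H]1CC[C@@H](C)C(=C)C1=O | intermediate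
5 | 5,7-dihydroxy-4-phenyl-2H-chromen-2-one | O=c1cc(-c2ccccc2)c2c(O)cc(O)cc2o1 | starting material
6 | 5,7-bis(tert-butyldimethylsilyloxy)-4-phenyl-2H-chromen-2-one | O=c1cc(-c2ccccc2)c2c(O[Si](C)(C)C(C)(C)C)cc(O[Si](C)(C)C(C)(C)C)cc2o1 | intermediate
7 | (4S)-5,7-bis(tert-butyldimethylsilyloxy)-4-phenylchroman-2-one | O=C1C[C@@H](c2ccccc2)c2c(O[Si](C)(C)C(C)(C)C)cc(O[Si](C)(C)C(C)(C)C)cc2O1 | intermediate
8 | 3,5-bis(tert-butyldimethylsilyloxy)-2-[(1S)-3-hydroxy-1-phenyl-4-(trimethylsilyl)-3-[(trimethylsilyl)methyl]butyl]phenol | C[Si](C)(C)CC(O)(C[Si](C)(C)C)C[C@@H](c1ccccc1)c1c(O)cc(O[Si](C)(C)C(C)(C)C)cc1O[Si](C)(C)C(C)(C)C | intermediate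
9 | 3,5-bis(tert-butyldimethylsilyloxy)-2-[(1S)-1-phenyl-3-[(trimethylsilyl)methyl]but-3-en-1-yl]phenol | C=C(C[Si](C)(C)C)C[C@@H](c1ccccc1)c1c(O)cc(O[Si](C)(C)C(C)(C)C)cc1O[Si](C)(C)C(C)(C)C | intermediate
10 | trimethyl{(4S)-2-methylidene-4-phenyl-4-[2,4,6-tris(tert-butyldimethylsilyloxy)phenyl]butyl}silane | C=C(C[Si](C)(C)C)C[C@@H](c1ccccc1)c1c(O[Si](C)(C)C(C)(C)C)cc(O[Si](C)(C)C(C)(C)C)cc1O[Si](C)(C)C(C)(C)C | intermediate
11 | trimethylsilyl enol ether of the conjugate adduct (C1=C6, OSiMe3 on C6; 3R,6S ring, 5S chain) | CC(C)[C@@H]1CC[C@@H](C)C(CCC(=C)C[C@@H](c2ccccc2)c2c(O[Si](C)(C)C(C)(C)C)cc(O[Si](C)(C)C(C)(C)C)cc2O[Si](C)(C)C(C)(C)C)=C1O[Si](C)(C)C | intermediate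
12 | lithium enolate corresponding to 11 | CC(C)[C@@H]1CC[C@@H](C)C(CCC(=C)C[C@@H](c2ccccc2)c2c(O[Si](C)(C)C(C)(C)C)cc(O[Si](C)(C)C(C)(C)C)cc2O[Si](C)(C)C(C)(C)C)=C1[O-].[Li+] | intermediate
13 | (3R,6S)-3-methyl-2-{(5S)-3-methylidene-5-phenyl-5-[2,4,6-tris(tert-butyldimethylsilyloxy)phenyl]pentyl}-6-(propan-2-yl)cyclohex-1-en-1-yl trifluoromethanesulfonate | CC(C)[C@@H]1CC[C@@H](C)C(CCC(=C)C[C@@H](c2ccccc2)c2c(O[Si](C)(C)C(C)(C)C)cc(O[Si](C)(C)C(C)(C)C)cc2O[Si](C)(C)C(C)(C)C)=C1OS(=O)(=O)C(F)(F)F | intermediate
14 | triene: as 13 with ethenyl in place of the triflate group | CC(C)[C@@H]1CC[C@@H](C)C(CCC(=C)C[C@@H](c2ccccc2)c2c(O[Si](C)(C)C(C)(C)C)cc(O[Si](C)(C)C(C)(C)C)cc2O[Si](C)(C)C(C)(C)C)=C1C=C | intermediate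
15 | tris-silyl ether of 16 (ring-B diene C1=C6–C5=C4; 5S,8R ring, 1S chain) | CC(C)[C@@H]1CC[C@@H](C)C2=C1C=C(CC2)C[C@@H](c1ccccc1)c1c(O[Si](C)(C)C(C)(C)C)cc(O[Si](C)(C)C(C)(C)C)cc1O[Si](C)(C)C(C)(C)C | intermediate
16 | 2-[(1S)-2-[(5S,8R)-8-methyl-5-(propan-2-yl)-1,2,5,6,7,8-hexahydronaphthalen-3-yl]-1-phenylethyl]benzene-1,3,5-triol | CC(C)[C@@H]1CC[C@@H](C)C2=C1C=C(CC2)C[C@@H](c1ccccc1)c1c(O)cc(O)cc1O | intermediate
17 | (1R,4S,7S,10R,4′S)-4′-phenylspiro[cadin-5-ene-4,2′-chroman]-5′,7′-diol | CC(C)[C@@H]1CC[C@@H](C)[C@H]2CC[C@@]3(C=C12)C[C@@H](c1ccccc1)c1c(O)cc(O)cc1O3 | intermediate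
18 | 6′,8′-bis(dimethyliminiomethyl) derivative of 17, dichloride | CC(C)[C@@H]1CC[C@@H](C)[C@H]2CC[C@@]3(C=C12)C[C@@H](c1ccccc1)c1c(O)c(C=[N+](C)C)c(O)c(C=[N+](C)C)c1O3.[Cl-].[Cl-] | intermediate
19 | guajadial D | CC(C)[C@@H]1CC[C@@H](C)[C@H]2CC[C@@]3(C=C12)C[C@@H](c1ccccc1)c1c(O)c(C=O)c(O)c(C=O)c1O3 | target

## Step count and risk

Total step count: 11. Longest linear sequence: 10 steps (5 → 19, steps 2–11); the menthone branch (step 1) joins at step 6.

**Step 10 (key step).**
- What may go wrong:
  - Protonation on the wrong face of C1, either through the minor half-chair with pseudoequatorial methyl and isopropyl groups or because the pseudoaxial isopropyl group shields the intended face.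
  - Loss of H-7 from the allyl cation, which moves the double bond to C6=C7 and scrambles C7.
  - Oxidative aromatisation of the ring-B diene.
  - Re-ionisation of the product, with epimerisation at C4.
- Fallback: it sets out from 4 and 10 and comes back at 17, and fixes C1 before ring B exists.
  - Hosomi–Sakurai addition of 10 to 4 with TiCl4 (CH2Cl2, –78 °C), then quench of the titanium enolate at –78 °C with 2,6-di-tert-butyl-4-methylphenol, should give by kinetic protonation anti to the pseudoaxial methyl group the cis ketone F1.
  - CH2=CHMgBr/CeCl3 (THF, –78 °C) should add anti to the axial side chain and give the tertiary allylic alcohol F2.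
  - Ring-closing metathesis with the catalyst of step 8 closes ring B as the bicyclic allylic alcohol F3.
  - Bu4NF/AcOH gives the triol F4.
  - Catalytic camphor-10-sulfonic acid ionises the C6 hydroxyl group; the same allyl cation forms with H-1 already in place, and phenol capture at C4 leads to 17.

**Step 6.**
- What may go wrong: protodesilylation of the allylsilane by the acid before silyl transfer turns over; conjugate addition of the electron-rich arene in place of the allylsilane; cleavage of an aryl silyl ether by MeLi followed by sulfonylation of the phenoxide.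
- Fallback: it sets out from 4 and 10 and comes back at 13, and makes the enolate by deprotonation instead. Stoichiometric TiCl4 (CH2Cl2, –78 °C) with ordinary aqueous work-up gives the ketone F5 as a mixture at C1, which is of no consequence. KN(SiMe3)2 (THF, –78 °C) should remove the less hindered C1 methine proton in preference to the C7 proton next to the isopropyl group, and the triflimide reagent of step 6 then gives 13.

**Step 11.**
- What may go wrong: ionisation of the tertiary allylic ether under the HCl and iminium conditions; a second formylation that stalls on the deactivated ring.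
- Fallback: it sets out from 17 and comes back at 19, and replaces electrophilic substitution by directed metalation. MOMCl/iPr2NEt gives the bis(methoxymethyl) ether F6. n-BuLi (THF, 0 °C) then DMF, followed in the same flask by s-BuLi/TMEDA (–78 °C) then DMF, should lithiate first between the two acetal oxygens and then between the acetal and ring oxygens, and give the dialdehyde F7. NaHSO4·SiO2 in CH2Cl2 at 20 °C removes the two chelated acetals to give 19.

**Step 3.**
- What may go wrong: slow hydride transfer to the crowded C4′ next to the peri silyloxy group, over-reduction of the lactone to the lactol, and low enantioselectivity.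
- Fallback: it sets out from 6 and comes back at 7. Hydrogenation (H2, Pd/C, EtOAc) gives the racemic lactone F8, which is resolved by preparative chromatography on a chiral stationary phase to (S)-7.

## Further compounds

F1 | step 10 | (2R,3R,6S)-3-methyl-2-{(5S)-3-methylidene-5-phenyl-5-[2,4,6-tris(tert-butyldimethylsilyloxy)phenyl]pentyl}-6-(propan-2-yl)cyclohexan-1-one (side chain cis to methyl) | CC(C)[C@@H]1CC[C@@H](C)[C@@H](CCC(=C)C[C@@H](c2ccccc2)c2c(O[Si](C)(C)C(C)(C)C)cc(O[Si](C)(C)C(C)(C)C)cc2O[Si](C)(C)C(C)(C)C)C1=O
F2 | step 10 | 1-ethenyl carbinol from F1 (vinyl trans to the side chain) | CC(C)[C@@H]1CC[C@@H](C)[C@@H](CCC(=C)C[C@@H](c2ccccc2)c2c(O[Si](C)(C)C(C)(C)C)cc(O[Si](C)(C)C(C)(C)C)cc2O[Si](C)(C)C(C)(C)C)[C@]1(O)C=C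
F3 | step 10 | ring-B allylic alcohol (C4=C5, hydroxyl on C6, H-1 trans to OH), tris-silyl ether | CC(C)[C@@H]1CC[C@@H](C)[C@H]2CCC(C[C@@H](c3ccccc3)c3c(O[Si](C)(C)C(C)(C)C)cc(O[Si](C)(C)C(C)(C)C)cc3O[Si](C)(C)C(C)(C)C)=C[C@]12O
F4 | step 10 | ring-B allylic alcohol with free benzene-1,3,5-triol | CC(C)[C@@H]1CC[C@@H](C)[C@H]2CCC(C[C@@H](c3ccccc3)c3c(O)cc(O)cc3O)=C[C@]12O
F5 | step 6 | ketone of constitution F1, both C1 epimers | CC(C)[C@@H]1CC[C@@H](C)C(CCC(=C)C[C@@H](c2ccccc2)c2c(O[Si](C)(C)C(C)(C)C)cc(O[Si](C)(C)C(C)(C)C)cc2O[Si](C)(C)C(C)(C)C)C1=O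
F6 | step 11 | 5′,7′-bis(methoxymethyl) ether of 17 | CC(C)[C@@H]1CC[C@@H](C)[C@H]2CC[C@@]3(C=C12)C[C@@H](c1ccccc1)c1c(OCOC)cc(OCOC)cc1O3
F7 | step 11 | 5′,7′-bis(methoxymethyl) ether of 19 | CC(C)[C@@H]1CC[C@@H](C)[C@H]2CC[C@@]3(C=C12)C[C@@H](c1ccccc1)c1c(OCOC)c(C=O)c(OCOC)c(C=O)c1O3
F8 | step 3 | racemic 5,7-bis(tert-butyldimethylsilyloxy)-4-phenylchroman-2-one | O=C1CC(c2ccccc2)c2c(O[Si](C)(C)C(C)(C)C)cc(O[Si](C)(C)C(C)(C)C)cc2O1
A1 | alternative 1 | (4aS,5R,8S)-5-methyl-8-(propan-2-yl)-4,4a,5,6,7,8-hexahydronaphthalen-2(3H)-one | CC(C)[C@@H]1CC[C@@H](C)[C@@H]2CCC(=O)C=C12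
A2 | alternative 1 | (1S,4R,4aR)-4-methyl-7-methylidene-1-(propan-2-yl)-1,2,3,4,4a,5,6,7-octahydronaphthalene | CC(C)[C@@H]1CC[C@@H](C)[C@H]2CCC(=C)C=C12
A3 | alternative 1 | 2,4,6-trihydroxybenzene-1,3-dicarbaldehyde | O=Cc1c(O)cc(O)c(C=O)c1O
A4 | alternative 1 | o-quinone methide from A3 and benzaldehyde | O=CC1=C(O)C(C=O)=C(O)C(=Cc2ccccc2)C1=O
A5 | alternative 2 | (4aR,5R,8S)-5-methyl-2-[(E)-2-phenylethenyl]-8-(propan-2-yl)-2,3,4,4a,5,6,7,8-octahydronaphthalen-2-ol (either C2 epimer) | CC(C)[C@@H]1CC[C@@H](C)[C@H]2CCC(O)(/C=C/c3ccccc3)C=C12
A6 | alternative 3 | (2Z,4S)-2-{[(3R,6S)-3-methyl-6-(propan-2-yl)cyclohex-1-en-1-yl]methylidene}-4-phenylchroman-5,7-diol | CC(C)[C@@H]1CC[C@@H](C)C=C1/C=C1/C[C@@H](c2ccccc2)c2c(O)cc(O)cc2O1
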